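Count half-lives. L and E make J, and J is then lost, so what I am asked is how much J outlasts the time each flask stands.

| flask | L | E | Q | temperature | remark | time |
|---|---|---|---|---|---|---|
| north | 0.45 M | 0.45 M | 0.68 M (fed, over 1.0 s) | 65 °C | run made earlier; the fed solution adds 0.25 times the starting volume |  |
| Friday's | 0.45 M | 0.450 M | 0.450 M (fed, over 1.0 s) | 65 °C | the fed solution adds 0.25 times the starting volume | 3.0 min |
| Sunday's | 0.45 M | 0.450 M | 0.450 M (fed, over 1.0 s) | 35 °C | the fed solution adds 0.25 times the starting volume | 3.0 min |
| Wednesday's | 0.45 M | 0.450 M | 0.450 M (fed, over 1.0 s) | 5 °C | the fed solution adds 0.25 times the starting volume | 3.0 min |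

- north (time / s: J / %, L / %): 10.0: 3.7, 12.1; 12.0: 2.7, 9.3; 25.0: 0.7, 4.1; 40.0: 0.3, 1.8

(each reading ± 0.3 percentage points)

- which flask leads in amount of J, in percent of the L charged ("all alike" within 1.5 percentage points) (Friday's / Sunday's / Wednesday's / all alike)
- how much J is there at the end, in percent of the L charged: Friday's
- how much J is there at the end, in percent of the L charged: Sunday's
- how much J is there at the end, in percent of the L charged: Wednesday's

- a species is counted by the L in it: one D counts as two
- charges are per starting volume, the dose included; the dosed solution carries all of it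
- steps under discussion: L + E <-> J; Q + E <-> X; J -> G; Q <-> Z; L + J -> D
- the earlier runs do not show what temperature does; that part of a forecast is a guess

In the north run J falls from 3.7% at 10.0 s to 0.7% at 25.0 s. If the fall is exponential, that reads as a half-life of 6.24 s. I fold this and the flask's time into one number, the half-life count: the time the flask stands divided by the apparent half-life of J. That half-life is read at the north run's temperature and charges, so it belongs to both. For Friday's, at the north run's temperature but with 0.450 M of Q against 0.68 M, I take the same half-life as an estimate, and the count is about 28.8. Each half-life divides J by 2, so Friday's J ends at 2.10 × 10⁻⁹ of its earlier value, which I call zero.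

Is one number enough? The later readings, 0.7% and then 0.3% at 40.0 s, give a longer half-life of 12.3 s, though they lie close to the scatter of 0.3 percentage points. That still makes the count 14.7, so Friday's verdict stands. For Sunday's and Wednesday's it is not enough, because the north run shows no half-life at 35 °C or 5 °C. My pick of Wednesday's as the leader is therefore a guess that cold lengthens the half-life.

The forecast also names Wednesday's. It gives Friday's 0.1% (0% to 1%), Sunday's 8% (1% to 28%) and Wednesday's 45% (18% to 66%). On the cold flasks it says: “Temperature is a guess.”

The flasks give 0% for Friday's, as the count of 28.8 said, 2.64% for Sunday's and 51.4% for Wednesday's, so Wednesday's leads. The forecast stands 5.4 points high on Sunday's and 6.4 points low on Wednesday's.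

    L + E ⇌ J (K = 21.0 M⁻¹, k = 3.30 M⁻¹ s⁻¹, Ea = 52.0 kJ mol⁻¹, ΔH = −30.0 kJ mol⁻¹)
    Q + E ⇌ X (K = 2.00 M⁻¹, k = 6.20 M⁻¹ s⁻¹, Ea = 59.0 kJ mol⁻¹, ΔH = −35.0 kJ mol⁻¹)
    J → G (k = 0.0240 s⁻¹, Ea = 86.0 kJ mol⁻¹)
    Q ⇌ Z (K = 0.250, k = 0.0880 s⁻¹, Ea = 79.0 kJ mol⁻¹, ΔH = −17.0 kJ mol⁻¹)
    L + J → D (k = 0.0660 M⁻¹ s⁻¹, Ea = 40.0 kJ mol⁻¹)
    (constants at 35 °C)

A neighbouring flask is Friday's kept at 80 °C, with the same charges and time. I have no half-life read at that temperature, but if it is no longer than the 6.24 s read from the north run, the count is at least 28.8, and I expect no J. That flask ends at 0% of J, with 93.7% in G and 6.33% in D.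

(The runs were computed from invented constants, noise included.)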